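A leftover comes first: violet's last reading still leaves 46.1% of its L outside J, so we count what a flask turns over in mM, not in percent.

| flask | L | D | remark | time |
|---|---|---|---|---|
| amber | 10 mM | 5.5 mM (held) | run made earlier |  |
| violet | 15 mM | 5.5 mM (held) | run made earlier |  |
| flask | 20 mM | 5.5 mM (held) |  | 30 h |

- amber (time / h: J / %, E / %): 5.00: 16.1, 0; 10.0: 31.8, 4.1; 15.0: 46.5, 16.5; 20.0: 59.7, 27.4; 25.0: 66.3, 36.5
- violet (time / h: J / %, E / %): 2.00: 2.9, 0; 6.00: 15.0, 1.0; 12.0: 25.7, 7.8; 15.0: 35.9, 10.9; 25.0: 53.9, 34.1

(each reading ± 1 percentage point)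

1. J and E together at 30 h, in percent of the L charged
2. concentration of G in solution at 30 h, in percent of saturation

- for J the E are counted in
- as a solid, counted per litre of solution: E, L
- at the start none of D is in solution
- at the start none of L is in solution
- G is what D becomes in solution

1. The charge of L. By hand, a bigger charge should make more J. At 15.0 h, amber holds 4.65 mM and violet 5.38 mM. The charge rose by a factor 1.50, but J in mM rose by 1.16. So in these readings J in mM rises less than the charge, which we read as close to zero order in L.

2. The time. By hand, J grows with the hours while the rate holds. We therefore define the making rate: mM of J, E counted in, per hour since the start. Violet's last reading gives 0.323 mM h⁻¹. Amber's readings bend after 59.7%, gaining 0.132 mM h⁻¹ in its last interval. At that bend amber had 4.03 mM of its charge outside J. At this rate our flask reaches 48.5% of its charge and keeps 10.3 mM outside J, more than at amber's bend, so we commit to this figure.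

3. The gas. D is the same in both runs, so the readings show nothing of its effect, and we give no figure for [G].

The forecast says 46% and 60%, on the ground that the rate “looks zero order while solid L remains”. Our yield is higher.

The flask gives 50.4% and 2.81%.

    D ⇌ G, rate k1*(csat - [G]) (kL = 0.0690 h⁻¹)
    Q + G → J (k = 370 M⁻¹ h⁻¹)
    G + J → X (k = 64.0 M⁻¹ h⁻¹)
    E ⇌ J, rate k4*(cs4 - [J]) while solid is left; crystals form when [J] > cs4 (solubility = 2.80 mM, k = 0.940 h⁻¹)
    Q ⇌ Z (K = 0.910, k = 0.0140 h⁻¹)
    L ⇌ Q, rate k6*(cs6 - [Q]) while solid is left; crystals form when [Q] > cs6 (solubility = 16.0 mM, k = 1.20 h⁻¹)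

The flask's making rate, averaged over its 30 h, is 0.336 mM h⁻¹, and 0.069 h⁻¹ times saturation gives the feed of G into a solution free of G, 0.380 mM h⁻¹, more than that rate. With 50 mM of L over the same time, the rate 0.323 mM h⁻¹ predicts 19.4%; that flask gives 21.1%, or 0.352 mM h⁻¹. In our flask L dissolved first, with half its turnover done by 0.810 h, and stood at 0% at 15.0 h. Q + G to J then ran on from the dissolved Q, which fell from 60.0% to 28.8%, while J rose from 26.2% to 50.4% and [G] stood at 0.155 mM at 30.0 h.

The readings were generated by integration with constants of no real substance.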